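**Retrosynthetic overview**
1. Target 30 ⇐ diol 28 (acylation of the less hindered C5–OH) ⇐ angelate 26 (syn-dihydroxylation anti to the allylic ester) ⇐ allylic alcohol 24.
2. Six-membered enone ring (formed last) ⇐ carbonyl-ene closure of a cis-1,3 formyl/isopropenyl pair on the cyclobutane, then oxidation and isomerisation.
3. Cyclobutanone and seven-membered ring (formed together) ⇐ bridged intramolecular [2+2] of a (Z)-vinylketene with the terminal double bond of an (E)-1,3-diene: acyclic acid 13 → bicyclo[4.1.1]octenone 16.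
4. Acid 13 ⇐ Z-selective Wittig of α-silyloxy aldehyde 9 with a β-carboxy ylide; 9 ⇐ (S)-pantolactone, which supplies C4 and the gem-dimethyl carbon.
5. C4 directs the facial course of the cycloaddition and then the dihydroxylation (C5, C6); the ring carbons follow from alkene geometry and the tether.

Assumption: (S)-pantolactone, angelic acid and (R)-2-methylbutanoic acid are bought as single isomers; ring compounds are numbered as bicyclo[4.1.1]octane (C1 = methyl-bearing bridgehead, C7 = carbonyl bridge) and tricyclo[5.4.0.0^2,8]undecane (C9 = enone carbonyl), and the CIP descriptors in the names were assigned by hand, so the SMILES are authoritative.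

**Step 1**
Reactants: 1 (S)-pantolactone; 2 tert-butyldimethylsilyl chloride
Product: 3 (3S)-3-[(tert-butyldimethylsilyl)oxy]-4,4-dimethyloxolan-2-one
Conditions: TBSCl, imidazole, DMF, rt
Reagents that add atoms: tert-butyldimethylsilyl chloride CC(C)(C)[Si](C)(C)Cl
Why: Imidazole-promoted silylation of the secondary alcohol, which leaves the (S) centre (the future C4 of the target) untouched.

**Step 2**
Reactants: 3; 4 N,O-dimethylhydroxylamine hydrochloride
Product: 5 (2S)-2-[(tert-butyldimethylsilyl)oxy]-4-hydroxy-N-methoxy-N,3,3-trimethylbutanamide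
Conditions: Me(MeO)NH·HCl, AlMe3, CH2Cl2, 0 °C → rt
Reagents that add atoms: N,O-dimethylhydroxylamine hydrochloride Cl.CNOC
Why: Weinreb aminolysis of the lactone by the aluminium amide opens the ring and differentiates the two termini (primary alcohol versus latent aldehyde) without touching the stereocentre.

**Step 3**
Reactants: 5
Product: 6 (2S)-2-[(tert-butyldimethylsilyl)oxy]-N-methoxy-N,3,3-trimethyl-4-oxobutanamide
Conditions: Dess–Martin periodinane, CH2Cl2, rt (used at once)
Reagents that add atoms: none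
Why: Dess–Martin oxidation of the neopentyl primary alcohol gives an aldehyde with a quaternary α-carbon, so neither enolisation nor β-elimination is possible.

**Step 4**
Reactants: 6; 7 diethyl (2-methylprop-2-en-1-yl)phosphonate
Product: 8 (2S,4E)-2-[(tert-butyldimethylsilyl)oxy]-N-methoxy-N,3,3,6-tetramethylhepta-4,6-dienamide
Conditions: 7, n-BuLi, THF, −78 °C; then 6, HMPA, −78 °C → rt
Reagents that add atoms: diethyl (2-methylprop-2-en-1-yl)phosphonate CCOP(=O)(OCC)CC(C)=C
Why: Horner–Wadsworth–Emmons olefination with the lithiated allylic phosphonate (HMPA drives the elimination) gives the (E)-1,3-diene, and the aldehyde reacts far faster than the Weinreb amide at −78 °C.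

**Step 5**
Reactants: 8
Product: 9 (2S,4E)-2-[(tert-butyldimethylsilyl)oxy]-3,3,6-trimethylhepta-4,6-dienal
Conditions: DIBAL-H, THF, −78 °C; Rochelle salt work-up
Reagents that add atoms: none
Why: Hydride reduction of the Weinreb amide stops at the aldehyde through the stable N-methoxy chelate, and the α-silyloxy centre does not epimerise at −78 °C.

**Step 6**
Reactants: 10 3-bromo-2-methylpropanoic acid (racemic); 11 triphenylphosphine
Product: 12 (2-carboxypropyl)triphenylphosphonium bromide (racemic)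
Conditions: PPh3, MeCN, reflux
Reagents that add atoms: triphenylphosphine c1ccc(cc1)P(c1ccccc1)c1ccccc1
Why: SN2 quaternisation of the phosphine by the primary bromide gives the Wittig salt, whose racemic methyl-bearing centre is erased in step 8.

**Step 7**
Reactants: 9; 12
Product: 13 (3Z,5R,7E)-5-[(tert-butyldimethylsilyl)oxy]-2,6,6,9-tetramethyldeca-3,7,9-trienoic acid (both C2 epimers)
Conditions: 12, NaHMDS (2 equiv per 12), THF, −78 → 0 °C; then 9, −78 °C → rt; 1 M HCl work-up
Reagents that add atoms: (2-carboxypropyl)triphenylphosphonium bromide [Br-].CC(C[P+](c1ccccc1)(c1ccccc1)c1ccccc1)C(=O)O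
Why: Wittig reaction of the non-stabilised β-carboxylato ylide with the α-silyloxy aldehyde under kinetic control gives the (Z)-β,γ-unsaturated acid, the carboxylate form suppressing retro-Michael loss of the ylide.

**Step 8**
Reactants: 13
Product: 16 (1R,4R,6R,8R)-4-[(tert-butyldimethylsilyl)oxy]-1,5,5-trimethyl-8-(prop-1-en-2-yl)bicyclo[4.1.1]oct-2-en-7-one, via acid chloride 14 (not isolated), via vinylketene 15 (not isolated)
Conditions: (COCl)2, cat. DMF, CH2Cl2, 0 °C → rt, evaporate; then slow addition to Et3N, toluene, 100 °C, final 0.005 M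
Reagents that add atoms: none
Why: Proposed new method: α-deprotonation of the β,γ-unsaturated acid chloride gives the (Z)-vinylketene, whose electrophilic central carbon (C1 of 13) bonds to the diene terminus C7 (leaving an allyl cation) while the ketene α-carbon C2 closes on C8, so the bridged mode forms the cyclobutanone and the cycloheptene together; the alkene adds suprafacially (E geometry puts the isopropenyl anti to the four-carbon bridge), the quaternary methyl centre follows from the tether, and the tether is expected to fold under the flat ketene carbon with the OTBS group outward, which places it on the C8 side; the closest known reactions are the intramolecular vinylketene–alkene [2+2] cycloadditions that give bicyclo[3.1.1]heptan-6-ones (chrysanthenone and β-trans-bergamotene type) and the regiochemistry of ketene additions to 1,3-dienes.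

**Step 9**
Reactants: 16; 17 (methoxymethyl)triphenylphosphonium chloride; 18 water
Product: 20 (1R,4R,6S,7R,8R)-4-[(tert-butyldimethylsilyl)oxy]-1,5,5-trimethyl-8-(prop-1-en-2-yl)bicyclo[4.1.1]oct-2-ene-7-carbaldehyde, via methyl enol ether 19 (not isolated)
Conditions: Ph3P(CH2OMe)Cl, KOtBu, THF, 0 → 45 °C; then 1 M aq. HCl, THF, rt
Reagents that add atoms: (methoxymethyl)triphenylphosphonium chloride [Cl-].COC[P+](c1ccccc1)(c1ccccc1)c1ccccc1; water O
Why: Wittig methoxymethylenation of the strained, non-enolisable cyclobutanone and enol ether hydrolysis give the one-carbon-homologated aldehyde, and acid-mediated enolisation equilibrates C7 to the exo epimer (formyl anti to the four-carbon bridge, cis to the isopropenyl group).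

**Step 10**
Reactants: 20
Product: 21 (1R,2S,4R,7R,8R)-4-[(tert-butyldimethylsilyl)oxy]-3,3,7-trimethyl-11-methylidenetricyclo[5.4.0.0^2,8]undec-5-en-9-ol (C9 epimer mixture)
Conditions: Me2AlCl, CH2Cl2, −78 → −30 °C
Reagents that add atoms: none
Why: Lewis-acid-promoted intramolecular carbonyl-ene reaction between the cis-1,3 formyl and isopropenyl groups closes the six-membered ring through a six-centre transition state that transfers a methyl hydrogen and so avoids a free cyclobutylcarbinyl cation; the new carbinol centre is removed in step 11.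

**Step 11**
Reactants: 21
Product: 23 (1R,2S,4R,7R,8R)-4-[(tert-butyldimethylsilyl)oxy]-3,3,7,11-tetramethyltricyclo[5.4.0.0^2,8]undeca-5,10-dien-9-one, via β,γ-unsaturated ketone 22 (not isolated)
Conditions: Dess–Martin periodinane, CH2Cl2, rt; then DBU (cat.), rt
Reagents that add atoms: none
Why: Dess–Martin oxidation gives the β,γ-unsaturated ketone, whose doubly activated C10 hydrogens allow base-mediated isomerisation to the conjugated trisubstituted enone, while C8 cannot epimerise because it is a bridgehead.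

**Step 12**
Reactants: 23
Product: 24 (1R,2S,4R,7R,8R)-4-hydroxy-3,3,7,11-tetramethyltricyclo[5.4.0.0^2,8]undeca-5,10-dien-9-one
Conditions: HF·pyridine, THF/pyridine, 0 °C → rt
Reagents that add atoms: none
Why: Fluoride-mediated Si–O cleavage frees the C4 alcohol with retention and without affecting the enone.

**Step 13**
Reactants: 24; 25 angelic acid
Product: 26 (1R,2S,4R,7R,8R)-3,3,7,11-tetramethyl-9-oxotricyclo[5.4.0.0^2,8]undeca-5,10-dien-4-yl (2Z)-2-methylbut-2-enoate
Conditions: angelic acid, 2,4,6-trichlorobenzoyl chloride, Et3N, toluene, rt; then 24, 80 °C (no DMAP)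
Reagents that add atoms: angelic acid C/C=C(/C)C(=O)O
Why: Yamaguchi-type esterification through the mixed trichlorobenzoic anhydride acylates the hindered alcohol with retention at C4 and, without DMAP, without Z→E isomerisation to the tiglate.

**Step 14**
Reactants: 26; 27 N-methylmorpholine N-oxide; 18 water
Product: 28 (1R,2S,4S,5S,6S,7R,8R)-5,6-dihydroxy-3,3,7,11-tetramethyl-9-oxotricyclo[5.4.0.0^2,8]undec-10-en-4-yl (2Z)-2-methylbut-2-enoate
Conditions: OsO4 (5 mol%), NMO, acetone/H2O, 0 °C → rt
Reagents that add atoms: N-methylmorpholine N-oxide C[N+]1([O-])CCOCC1; water O (oxygen transferred through catalytic osmium tetroxide O=[Os](=O)(=O)=O)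
Why: Upjohn dihydroxylation takes place at the only non-conjugated alkene and syn on its exo face anti to the allylic angelate (Kishi's rule, the concave face being blocked by the cyclobutane), which sets C5 and C6 as 4,5-trans-5,6-cis.

**Step 15**
Reactants: 28; 29 (R)-2-methylbutanoic acid
Product: 30 target CNP0206166.1, (1R,2S,4S,5S,6S,7R,8R)-6-hydroxy-3,3,7,11-tetramethyl-5-{[(2R)-2-methylbutanoyl]oxy}-9-oxotricyclo[5.4.0.0^2,8]undec-10-en-4-yl (2Z)-2-methylbut-2-enoate
Conditions: (R)-2-methylbutanoic acid, EDC·HCl, DMAP (cat.), CH2Cl2, −20 → 0 °C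
Reagents that add atoms: (R)-2-methylbutanoic acid CC[C@@H](C)C(=O)O
Why: Steglich esterification occurs at the C5 hydroxyl because the C6 hydroxyl is neopentylic (next to quaternary C7) and reacts much more slowly, and the α-centre of the acid is not enolised under these conditions.

**Compound list**
1 | (S)-pantolactone, (3S)-3-hydroxy-4,4-dimethyloxolan-2-one | CC1(C)COC(=O)[C@H]1O | starting material
2 | tert-butyldimethylsilyl chloride | CC(C)(C)[Si](C)(C)Cl | starting material
3 | (3S)-3-[(tert-butyldimethylsilyl)oxy]-4,4-dimethyloxolan-2-one | CC1(C)COC(=O)[C@H]1O[Si](C)(C)C(C)(C)C | intermediate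
4 | N,O-dimethylhydroxylamine hydrochloride | Cl.CNOC | starting material
5 | (2S)-2-[(tert-butyldimethylsilyl)oxy]-4-hydroxy-N-methoxy-N,3,3-trimethylbutanamide | CON(C)C(=O)[C@@H](O[Si](C)(C)C(C)(C)C)C(C)(C)CO | intermediate
6 | (2S)-2-[(tert-butyldimethylsilyl)oxy]-N-methoxy-N,3,3-trimethyl-4-oxobutanamide | CON(C)C(=O)[C@@H](O[Si](C)(C)C(C)(C)C)C(C)(C)C=O | intermediate
7 | diethyl (2-methylprop-2-en-1-yl)phosphonate | CCOP(=O)(OCC)CC(C)=C | starting material
8 | (2S,4E)-2-[(tert-butyldimethylsilyl)oxy]-N-methoxy-N,3,3,6-tetramethylhepta-4,6-dienamide | CON(C)C(=O)[C@@H](O[Si](C)(C)C(C)(C)C)C(C)(C)/C=C/C(C)=C | intermediate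
9 | (2S,4E)-2-[(tert-butyldimethylsilyl)oxy]-3,3,6-trimethylhepta-4,6-dienal | O=C[C@@H](O[Si](C)(C)C(C)(C)C)C(C)(C)/C=C/C(C)=C | intermediate
10 | 3-bromo-2-methylpropanoic acid (racemic) | CC(CBr)C(=O)O | starting material
11 | triphenylphosphine | c1ccc(cc1)P(c1ccccc1)c1ccccc1 | starting material
12 | (2-carboxypropyl)triphenylphosphonium bromide (racemic) | [Br-].CC(C[P+](c1ccccc1)(c1ccccc1)c1ccccc1)C(=O)O | intermediate
13 | (3Z,5R,7E)-5-[(tert-butyldimethylsilyl)oxy]-2,6,6,9-tetramethyldeca-3,7,9-trienoic acid (both C2 epimers) | OC(=O)C(C)/C=C\[C@@H](O[Si](C)(C)C(C)(C)C)C(C)(C)/C=C/C(C)=C | intermediate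
14 | acid chloride of 13 (not isolated) | ClC(=O)C(C)/C=C\[C@@H](O[Si](C)(C)C(C)(C)C)C(C)(C)/C=C/C(C)=C | intermediate
15 | (3Z,5R,7E)-5-[(tert-butyldimethylsilyl)oxy]-2,6,6,9-tetramethyldeca-1,3,7,9-tetraen-1-one, vinylketene (not isolated) | O=C=C(C)/C=C\[C@@H](O[Si](C)(C)C(C)(C)C)C(C)(C)/C=C/C(C)=C | intermediate
16 | (1R,4R,6R,8R)-4-[(tert-butyldimethylsilyl)oxy]-1,5,5-trimethyl-8-(prop-1-en-2-yl)bicyclo[4.1.1]oct-2-en-7-one; isopropenyl anti to the C2–C5 bridge, OTBS on the C8 side | CC(C)(C)[Si](C)(C)O[C@@H]1C=C[C@@]2(C)C(=O)[C@H]([C@@H]2C(C)=C)C1(C)C | intermediate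
17 | (methoxymethyl)triphenylphosphonium chloride | [Cl-].COC[P+](c1ccccc1)(c1ccccc1)c1ccccc1 | starting material
18 | water | O | starting material
19 | 7-(methoxymethylidene) analogue of 16, E/Z mixture (not isolated) | CC(C)(C)[Si](C)(C)O[C@@H]1C=C[C@@]2(C)C(=COC)[C@H]([C@@H]2C(C)=C)C1(C)C | intermediate
20 | (1R,4R,6S,7R,8R)-4-[(tert-butyldimethylsilyl)oxy]-1,5,5-trimethyl-8-(prop-1-en-2-yl)bicyclo[4.1.1]oct-2-ene-7-carbaldehyde; formyl and isopropenyl cis, both anti to the C2–C5 bridge | CC(C)(C)[Si](C)(C)O[C@@H]1C=C[C@@]2(C)[C@H](C=O)[C@H]([C@@H]2C(C)=C)C1(C)C | intermediate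
21 | (1R,2S,4R,7R,8R)-4-[(tert-butyldimethylsilyl)oxy]-3,3,7-trimethyl-11-methylidenetricyclo[5.4.0.0^2,8]undec-5-en-9-ol (C9 epimers) | CC(C)(C)[Si](C)(C)O[C@@H]1C=C[C@@]2(C)[C@@H]3C(O)CC(=C)[C@H]2[C@@H]3C1(C)C | intermediate
22 | (1R,2S,4R,7R,8R)-4-[(tert-butyldimethylsilyl)oxy]-3,3,7-trimethyl-11-methylidenetricyclo[5.4.0.0^2,8]undec-5-en-9-one (not isolated) | CC(C)(C)[Si](C)(C)O[C@@H]1C=C[C@@]2(C)[C@@H]3C(=O)CC(=C)[C@H]2[C@@H]3C1(C)C | intermediate
23 | (1R,2S,4R,7R,8R)-4-[(tert-butyldimethylsilyl)oxy]-3,3,7,11-tetramethyltricyclo[5.4.0.0^2,8]undeca-5,10-dien-9-one | CC(C)(C)[Si](C)(C)O[C@@H]1C=C[C@@]2(C)[C@@H]3C(=O)C=C(C)[C@H]2[C@@H]3C1(C)C | intermediate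
24 | (1R,2S,4R,7R,8R)-4-hydroxy-3,3,7,11-tetramethyltricyclo[5.4.0.0^2,8]undeca-5,10-dien-9-one | O[C@@H]1C=C[C@@]2(C)[C@@H]3C(=O)C=C(C)[C@H]2[C@@H]3C1(C)C | intermediate
25 | angelic acid, (2Z)-2-methylbut-2-enoic acid | C/C=C(/C)C(=O)O | starting material
26 | (1R,2S,4R,7R,8R)-3,3,7,11-tetramethyl-9-oxotricyclo[5.4.0.0^2,8]undeca-5,10-dien-4-yl (2Z)-2-methylbut-2-enoate | C/C=C(/C)C(=O)O[C@@H]1C=C[C@@]2(C)[C@@H]3C(=O)C=C(C)[C@H]2[C@@H]3C1(C)C | intermediate
27 | N-methylmorpholine N-oxide | C[N+]1([O-])CCOCC1 | starting material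
28 | (1R,2S,4S,5S,6S,7R,8R)-5,6-dihydroxy-3,3,7,11-tetramethyl-9-oxotricyclo[5.4.0.0^2,8]undec-10-en-4-yl (2Z)-2-methylbut-2-enoate | C/C=C(/C)C(=O)O[C@@H]1[C@@H](O)[C@@H](O)[C@@]2(C)[C@@H]3C(=O)C=C(C)[C@H]2[C@@H]3C1(C)C | intermediate
29 | (R)-2-methylbutanoic acid | CC[C@@H](C)C(=O)O | starting material
30 | CNP0206166.1, (1R,2S,4S,5S,6S,7R,8R)-6-hydroxy-3,3,7,11-tetramethyl-5-{[(2R)-2-methylbutanoyl]oxy}-9-oxotricyclo[5.4.0.0^2,8]undec-10-en-4-yl (2Z)-2-methylbut-2-enoate | C/C=C(/C)C(=O)O[C@@H]1[C@@H](OC(=O)[C@H](C)CC)[C@@H](O)[C@@]2(C)[C@@H]3C(=O)C=C(C)[C@H]2[C@@H]3C1(C)C | target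

**Step count**
Total steps: 15. Longest linear sequence: 14 (steps 1–5 and 7–15; step 6 is a one-step side branch).

**Steps most likely to fail, with fallbacks**

Step 8 (key cycloaddition). The (Z)-vinylketene can divert by a [1,5]-hydrogen shift from C5 to give a dienal, the seven-membered tether may close slowly, and the facial control by C5 is a prediction rather than a precedent. The fallback sets out from acid 13. It is coupled with pyrrolidine (EDC, HOBt) to give the pyrrolidine amide F1. Activation with Tf2O and 2,6-di-tert-butyl-4-methylpyridine in 1,2-dichloroethane (0 → 40 °C) generates the far more electrophilic keteniminium ion, which undergoes the same bridged [2+2] at low temperature to give the cyclobutaniminium triflate F2. Aqueous NaHCO3 hydrolysis brings the route back at 16.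

Step 10 (ene closure to the strained bicyclo[3.1.1] unit). A stepwise Prins pathway would give a pinanyl-type cation that can fragment or undergo Wagner–Meerwein shift. The fallback sets out from aldehyde 20. Thiol-catalysed radical hydroacylation (tert-dodecanethiol, AIBN, benzene, 80 °C) generates the acyl radical, which cyclises 6-endo onto the isopropenyl group to give the saturated tricyclic ketone F3. Dehydrogenation with IBX (DMSO/toluene, 70 °C) can only occur towards C10 and returns the route at enone 23, bypassing 21 and 22.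

Step 14 (dihydroxylation in the presence of the enone and the angelate). Over-oxidation of the conjugated alkenes would erode the yield. The fallback sets out from silyl ether 23 and oxidises before the angelate is present. OsO4/NMO gives the silyl ether diol F4 (anti to OTBS), and 2,2-dimethoxypropane/PPTS gives the acetonide F5. HF·pyridine then gives the C4 alcohol F6, and angeloylation as in step 13 gives the angelate acetonide F7. Aqueous acetic acid (60 °C) cleaves the acetonide and returns the route at diol 28.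

**Further compounds**
F1 | step 8 | (3Z,5R,7E)-5-[(tert-butyldimethylsilyl)oxy]-2,6,6,9-tetramethyl-1-(pyrrolidin-1-yl)deca-3,7,9-trien-1-one (C2 epimers) | O=C(N1CCCC1)C(C)/C=C\[C@@H](O[Si](C)(C)C(C)(C)C)C(C)(C)/C=C/C(C)=C
F2 | step 8 | pyrrolidinium (C7=N+) analogue of 16, trifluoromethanesulfonate salt | [O-]S(=O)(=O)C(F)(F)F.CC(C)(C)[Si](C)(C)O[C@@H]1C=C[C@@]2(C)C(=[N+]3CCCC3)[C@H]([C@@H]2C(C)=C)C1(C)C
F3 | step 10 | 4-[(tert-butyldimethylsilyl)oxy]-3,3,7,11-tetramethyltricyclo[5.4.0.0^2,8]undec-5-en-9-one, ring configuration as in 23 (C11 epimers) | CC(C)(C)[Si](C)(C)O[C@@H]1C=C[C@@]2(C)[C@@H]3C(=O)CC(C)[C@H]2[C@@H]3C1(C)C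
F4 | step 14 | 4-[(tert-butyldimethylsilyl)oxy]-5,6-dihydroxy-3,3,7,11-tetramethyltricyclo[5.4.0.0^2,8]undec-10-en-9-one, configuration as in 28 | CC(C)(C)[Si](C)(C)O[C@@H]1[C@@H](O)[C@@H](O)[C@@]2(C)[C@@H]3C(=O)C=C(C)[C@H]2[C@@H]3C1(C)C
F5 | step 14 | 5,6-O-isopropylidene derivative of F4 | CC(C)(C)[Si](C)(C)O[C@@H]1[C@H]4OC(C)(C)O[C@H]4[C@@]2(C)[C@@H]3C(=O)C=C(C)[C@H]2[C@@H]3C1(C)C
F6 | step 14 | 4-hydroxy-5,6-O-isopropylidene derivative (desilylated F5) | O[C@@H]1[C@H]4OC(C)(C)O[C@H]4[C@@]2(C)[C@@H]3C(=O)C=C(C)[C@H]2[C@@H]3C1(C)C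
F7 | step 14 | 5,6-O-isopropylidene derivative of 28 (4-angelate) | C/C=C(/C)C(=O)O[C@@H]1[C@H]4OC(C)(C)O[C@H]4[C@@]2(C)[C@@H]3C(=O)C=C(C)[C@H]2[C@@H]3C1(C)C
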